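**Assumption:** Mururin C has no stereocentres and no stereogenic double bonds, so it is achiral and no stereocontrol is needed anywhere in the route.

## Retrosynthetic overview

1. The third B-ring oxygen goes in last, by Br→OH exchange on an aryl bromide, so the catechol never needs protection.
2. The C2–aryl bond comes from C2–H arylation of 5-(3-hydroxypropyl)-7-methoxybenzofuran-3-carbaldehyde with 2-bromo-4-iodo-6-methoxyphenol.
3. Key step: the furan ring, already carrying the 3-CHO, is made by an oxidative radical [3+2] annulation of 4-(3-hydroxypropyl)-2-methoxyphenol with 3-(dimethylamino)acrolein; the C3–C3a bond forms at the free ortho carbon of a phenoxyl radical.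
4. Both arenes come from one intermediate, 4-iodoguaiacol, made from catechol; the side chain comes from allyl alcohol by B-alkyl Suzuki coupling.
5. Ring order: both benzene rings are purchased (catechol); the furan is the only ring built, in the key step.

## Route

**Step 1**
Reactants: 1, catechol (benzene-1,2-diol; used in 2-fold excess)
Product: 2, 2-methoxyphenol (guaiacol)
Conditions: MeI (1.0 equiv), K2CO3 (1.0 equiv), acetone, reflux; excess 1 removed by aqueous wash
Reagents that add atoms: iodomethane, CI
Why: Williamson mono-O-methylation; excess diol suppresses dimethylation, and the phenolic product is separated from neutral veratrole by base extraction.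

**Step 2**
Reactants: 2, 2-methoxyphenol
Product: 3, 4-iodo-2-methoxyphenol
Conditions: NIS (1.0 equiv), TsOH·H2O (10 mol %), MeCN, 0 °C → rt
Reagents that add atoms: N-iodosuccinimide, O=C1CCC(=O)N1I
Why: Electrophilic aromatic iodination; the free OH is the stronger director, so iodine enters para to it.

**Step 3**
Reactants: 3, 4-iodo-2-methoxyphenol; 4, allyl alcohol (prop-2-en-1-ol)
Product: 5, 4-(3-hydroxypropyl)-2-methoxyphenol (dihydroconiferyl alcohol)
Conditions: 4, 9-BBN-H (2.2 equiv), THF, 0 °C → rt; then 3, PdCl2(dppf) (5 mol %), 3 M aq K3PO4, THF/DMF, 60 °C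
Reagents that add atoms: none (9-BBN delivers only H)
Why: Anti-Markovnikov hydroboration followed by B-alkyl Suzuki–Miyaura coupling; the first equivalent of 9-BBN caps the OH as a borinate that hydrolyses on workup, and the aryl iodide couples despite the free phenol.

**Step 4 (key step)**
Reactants: 5, 4-(3-hydroxypropyl)-2-methoxyphenol; 6, (E)-3-(dimethylamino)acrolein (3 equiv)
Product: 7, 5-(3-hydroxypropyl)-7-methoxy-1-benzofuran-3-carbaldehyde
Conditions: FeCl3 (10 mol %), t-BuOOt-Bu (1.5 equiv, slow addition), HFIP, rt; then AcOH, 50 °C
Reagents that add atoms: none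
Why: Proposed new method: Fe(III)/peroxide oxidises 5 to an iron-bound phenoxyl radical whose only free ortho carbon (para is blocked) bonds to the nucleophilic α-carbon of the enaminal, the resulting α-amino radical is oxidised to an iminium, the phenol oxygen closes onto it and loss of Me2NH aromatises to the 3-formylbenzofuran with unambiguous regiochemistry; the closest known reactions are iron-catalysed oxidative phenol/alkene and phenol/β-ketoester [3+2] annulations and the Nenitzescu quinone–enaminone benzofuran synthesis.

**Step 5**
Reactants: 3, 4-iodo-2-methoxyphenol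
Product: 8, 2-bromo-4-iodo-6-methoxyphenol
Conditions: NBS (1.0 equiv), i-Pr2NH (10 mol %), CH2Cl2, 0 °C
Reagents that add atoms: N-bromosuccinimide, O=C1CCC(=O)N1Br
Why: Amine-mediated ortho-selective bromination of a phenol; the para position is blocked by iodine, leaving the one free ortho carbon.

**Step 6**
Reactants: 7, 5-(3-hydroxypropyl)-7-methoxy-1-benzofuran-3-carbaldehyde; 8, 2-bromo-4-iodo-6-methoxyphenol
Product: 9, 2-(3-bromo-4-hydroxy-5-methoxyphenyl)-5-(3-hydroxypropyl)-7-methoxy-1-benzofuran-3-carbaldehyde
Conditions: Pd(OAc)2 (5 mol %), Ag2O (0.75 equiv), 2-nitrobenzoic acid (1.5 equiv), HFIP, 50 °C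
Reagents that add atoms: none
Why: Pd-catalysed direct C–H arylation at C2, the only furan C–H; the C–I bond reacts selectively over the hindered, deactivated C–Br, and the mild acidic silver/HFIP conditions tolerate the free phenol, alcohol and aldehyde.

**Step 7**
Reactants: 9, the aryl bromide from step 6
Product: 10, Mururin C, 2-(3,4-dihydroxy-5-methoxyphenyl)-5-(3-hydroxypropyl)-7-methoxy-1-benzofuran-3-carbaldehyde
Conditions: Cu(acac)2 (10 mol %), N,N'-bis(4-hydroxy-2,6-dimethylphenyl)oxalamide (10 mol %), LiOH·H2O (5 equiv), degassed DMSO/H2O 4:1, 80 °C, Ar; then aq HCl/Na2S2O4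
Reagents that add atoms: lithium hydroxide (hydroxide oxygen), [Li+].[OH-]
Why: Ullmann-type Cu-catalysed hydroxylation of an ortho-bromophenol, the same change as the classical 5-bromovanillin → 5-hydroxyvanillin conversion; the aldehyde is deactivated by conjugation to the para-phenoxide, and anaerobic conditions with a reductive acidic quench protect the catechol.

## Compound list

1 | catechol (benzene-1,2-diol) | Oc1ccccc1O | starting material
2 | 2-methoxyphenol (guaiacol) | COc1ccccc1O | intermediate
3 | 4-iodo-2-methoxyphenol | COc1cc(I)ccc1O | intermediate
4 | allyl alcohol | C=CCO | starting material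
5 | 4-(3-hydroxypropyl)-2-methoxyphenol | COc1cc(CCCO)ccc1O | intermediate
6 | (E)-3-(dimethylamino)acrolein | CN(C)/C=C/C=O | starting material
7 | 5-(3-hydroxypropyl)-7-methoxy-1-benzofuran-3-carbaldehyde | O=Cc1coc2c(OC)cc(CCCO)cc12 | intermediate
8 | 2-bromo-4-iodo-6-methoxyphenol | COc1cc(I)cc(Br)c1O | intermediate
9 | 2-(3-bromo-4-hydroxy-5-methoxyphenyl)-5-(3-hydroxypropyl)-7-methoxy-1-benzofuran-3-carbaldehyde | COc1cc(-c2oc3c(OC)cc(CCCO)cc3c2C=O)cc(Br)c1O | intermediate
10 | Mururin C | COc1cc(-c2oc3c(OC)cc(CCCO)cc3c2C=O)cc(O)c1O | target

## Summary

**Total steps:** 7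
**Longest linear sequence:** 6 (steps 1, 2, 3, 4, 6, 7); step 5 is a one-step branch from 3.

**Steps most likely to fail, with fallbacks:**

1. **Step 4 (oxidative radical annulation).** Risks are phenol homodimerisation, quinone-methide formation and oxidation of the enaminal. Fallback: tether before bond formation. Add 5 to ethyl propiolate (oxa-Michael), α-brominate the aryloxyacrylate, close C3–C3a by vinyl-radical cyclisation onto the arene (Bu3SnH/AIBN), then convert the ester to the aldehyde (DIBAL-H, then MnO2).

2. **Step 6 (C2–H arylation with a free-phenol aryl iodide).** Risks are sluggish reaction of the electron-rich iodide and low reactivity of the electron-poor furan. Fallback: put the aryl group into the annulation partner. Convert the B-ring acetophenone (3-bromo-4-hydroxy-5-methoxyacetophenone) by Vilsmeier–Arnold reaction and Me2NH into the 3-aryl-3-(dimethylamino)acrolein, and use that in the step-4 annulation with 5 to give 9 directly.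

3. **Step 7 (late hydroxylation).** Risks are base sensitivity of the formylbenzofuran and air oxidation of the catechol. Fallback: install the oxygen before the union and carry it protected. Ortho-formylate 4-bromoguaiacol, Dakin-oxidise to 5-bromo-3-methoxycatechol, protect as the bis-MOM ether, arylate 7 with that bromide, and finish with HCl/MeOH instead of a C–O coupling.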